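**Retrosynthetic overview**
1. 29 ⇐ 28 (aryl ether cleavage) ⇐ 26: the ten-membered ring is closed last by tandem ethylene–alkyne cross-metathesis/diene–ene RCM (C3=C4 and C5=C16 in one operation).
2. 26 ⇐ 21: butanolide, C7–O and C6–Cl are made together by a Ti-templated oxidative chlorolactonization of an (E)-enynyl tertiary carbinol (key C–O step, new).
3. 21 ⇐ enynone 18 + methyl propanoate (Felkin aldol, C8/C17); 18 ⇐ methyl ketone 14 + TMS-propynal; C8–C9 by ethoxyvinyllithium opening of lactone 9, then Felkin reduction (C9).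
4. 9 ⇐ 4: ligand-controlled vinylation/lactonization (C2), Saegusa oxidation, Luche reduction, Mitsunobu inversion (C12).
5. 4 ⇐ 2 + 3: exo-selective catalytic asymmetric Diels–Alder makes the cyclohexene first (C1, C10, C11); ring order: cyclohexene → butanolide → ten-membered carbocycle.

Assumption: briarane locants are used throughout (C1 = quaternary ring carbon, C2–C9 around the ten-membered ring, C10–C14 complete the cyclohexene, C15 = 1-Me, C16 = exocyclic CH2, C17/C18/C19 = lactone CH/Me/C=O, C20 = 11-Me); β is the cyclohexene face carrying C15; the target is (1S,2S,3Z,6S,7R,8R,9S,10S,11R,12R,17R).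

**Step 1**
Reactants: 1 pent-1-en-3-one
Product: 2 (Z)-3-(tert-butyldimethylsilyloxy)penta-1,3-diene
Conditions: TBSOTf, Et3N, CH2Cl2, 0 °C
Reagents that add atoms: tert-butyldimethylsilyl triflate, CC(C)(C)[Si](C)(C)OS(=O)(=O)C(F)(F)F
Why: Soft enolization/O-silylation (silyl enol ether formation) of the ethyl ketone gives the 2-silyloxydiene, with the Z isomer (Me cis to OSi) as the usual outcome for ethyl ketones under R3SiOTf/Et3N.

**Step 2**
Reactants: 2 (Z)-3-(tert-butyldimethylsilyloxy)penta-1,3-diene; 3 ethyl (E)-3-methyl-4-oxobut-2-enoate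
Product: 4 ethyl (1S,2R,6S)-3-(tert-butyldimethylsilyloxy)-6-formyl-2,6-dimethylcyclohex-3-ene-1-carboxylate
Conditions: (R)-o-tolyl-CBS-oxazaborolidinium triflimide (10 mol %), CH2Cl2, −78 → −40 °C
Reagents that add atoms: none
Why: Catalytic enantioselective Diels–Alder reaction in which the cationic oxazaborolidine binds the formyl group of 3, the enol-ether terminus C11 bonds to C10 (OTBS "para" to CHO), the E-dienophile fixes 1-Me/10-CO2Et cis, and the CHO-exo approach known for Z-2-silyloxydienes with β-substituted enals puts the C11 methyl on the same face, while the catalyst directs the diene to the Si face of C1 (the (S)-catalyst is equally available should the facial sense prove opposite).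

**Step 3**
Reactants: 4 ethyl (1S,2R,6S)-3-(tert-butyldimethylsilyloxy)-6-formyl-2,6-dimethylcyclohex-3-ene-1-carboxylate
Product: 6 trans-fused O2–C9 γ-lactone (2S-vinyl) of the ring-A TBS enol ether, via hydroxy ester 5 (not isolated)
Conditions: CH2=CHMgBr/ZnCl2 (2:1, gives (CH2=CH)2Zn), (−)-MIB (10 mol %), toluene–THF, −30 → 0 °C; aq. NH4Cl; then DBU (0.2 equiv), toluene, 50 °C
Reagents that add atoms: divinylzinc, C=C[Zn]C=C
Why: Amino-alcohol-catalysed asymmetric alkenylzinc addition to the neopentyl aldehyde sets C2 as S under ligand control (the same sense as Felkin attack anti to the C10 branch), and the liberated alkoxide closes onto the neighbouring ester (5-exo-trig transesterification), which masks O2 and turns C9 into a mono-addition acyl donor.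

**Step 4**
Reactants: 6 trans-fused O2–C9 γ-lactone (2S-vinyl) of the ring-A TBS enol ether
Product: 7 O2–C9 lactone 12-oxo-13-ene (enone)
Conditions: Pd(OAc)2 (1.1 equiv), MeCN, rt
Reagents that add atoms: none
Why: Saegusa–Ito oxidation: palladation at C13 of the regiodefined enol ether and β-hydride elimination of H-14 give the Δ13 enone under neutral conditions that leave the epimerizable C11 centre untouched.

**Step 5**
Reactants: 7 O2–C9 lactone 12-oxo-13-ene (enone)
Product: 8 O2–C9 lactone 12β-ol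
Conditions: NaBH4, CeCl3·7H2O, MeOH, −78 °C
Reagents that add atoms: none
Why: Luche 1,2-reduction; the trans-lactone locks the half-chair with the C11 methyl axial on the β face, so hydride enters axially from the α face and gives the 12β (pseudo-equatorial) alcohol, which is inverted in the next step.

**Step 6**
Reactants: 8 O2–C9 lactone 12β-ol
Product: 9 O2–C9 lactone 12α-(4-methoxyphenyl) ether
Conditions: 4-MeOC6H4OH, PPh3, DIAD, toluene, 0 °C → rt
Reagents that add atoms: 4-methoxyphenol, COc1ccc(O)cc1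
Why: Mitsunobu etherification with a phenol proceeds by SN2 inversion at the allylic carbinol (SN2′ at neopentyl C14 is disfavoured), which sets the 12α oxygen of the target and installs an aryl ether that survives every later step.

**Step 7**
Reactants: 9 O2–C9 lactone 12α-(4-methoxyphenyl) ether; 10 ethyl vinyl ether
Product: 11 (2S)-2-hydroxy C9 ketone carrying a 1-ethoxyvinyl group
Conditions: t-BuLi, THF, −78 → 0 °C (10 → 1-ethoxyvinyllithium); then 9, −78 °C; aq. NH4Cl
Reagents that add atoms: none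
Why: Acyl substitution on the lactone by an α-alkoxyvinyllithium (acyl-anion equivalent) stops after one addition because the lithium hemiketal persists at −78 °C, forming the C8–C9 bond and releasing O2–H.

**Step 8**
Reactants: 11 (2S)-2-hydroxy C9 ketone carrying a 1-ethoxyvinyl group
Product: 13 (2S,9S)-2,9-dihydroxy C8 methyl ketone, via ethoxyvinyl diol 12 (not isolated)
Conditions: NaBH4, CeCl3·7H2O, MeOH, −78 °C; then aq. oxalic acid, THF, 0 °C
Reagents that add atoms: water, O
Why: Luche reduction of the C9 ketone under Felkin–Anh control (hydride anti to quaternary C1 and past H-10) gives 9S, and mild acid hydrolysis of the enol ether then unveils the C8 methyl ketone.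

**Step 9**
Reactants: 13 (2S,9S)-2,9-dihydroxy C8 methyl ketone
Product: 14 2,9-bis(triethylsilyl) ether methyl ketone
Conditions: TESOTf, 2,6-lutidine, CH2Cl2, −78 °C
Reagents that add atoms: triethylsilyl triflate, CC[Si](CC)(CC)OS(=O)(=O)C(F)(F)F
Why: O-silylation of both secondary alcohols protects them from the enolate steps and gives the bulky, non-chelating C9 silyloxy group needed for Felkin control at C8.

**Step 10**
Reactants: 14 2,9-bis(triethylsilyl) ether methyl ketone; 15 3-(trimethylsilyl)prop-2-ynal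
Product: 18 (6E)-enynone, via aldol 16 (not isolated), via mesylate 17 (not isolated)
Conditions: LDA, THF, −78 °C; 15; then MsCl, Et3N, −78 °C → rt
Reagents that add atoms: none
Why: Aldol condensation: kinetic deprotonation at the methyl group, addition to the ynal and E1cB elimination of the β-mesylate give the E enone, which forms the C6–C7 bond.

**Step 11**
Reactants: 18 (6E)-enynone; 19 methyl propanoate
Product: 20 (8R,17R)-β-hydroxy methyl ester (TMS-enyne)
Conditions: LDA, THF–DMPU (4:1), −78 °C (19 → Z(O)-enolate); then 18, −78 °C; AcOH quench at −78 °C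
Reagents that add atoms: none
Why: Aldol addition of the Z(O) lithium enolate to the ketone (1,2-addition at −78 °C): polar Felkin–Anh attack anti to the C9 silyloxy group sets 8R, and a Zimmerman–Traxler chair with the C9 branch equatorial gives the syn relationship, i.e. 17R.

**Step 12**
Reactants: 20 (8R,17R)-β-hydroxy methyl ester (TMS-enyne)
Product: 21 (8R,17R)-β-hydroxy methyl ester with terminal alkyne
Conditions: K2CO3, MeOH, 0 °C
Reagents that add atoms: none
Why: Methoxide-induced protodesilylation of the alkynylsilane frees the terminal alkyne needed for metathesis, and the silyl ethers and the methyl ester are unaffected at 0 °C.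

**Step 13**
Reactants: 21 (8R,17R)-β-hydroxy methyl ester with terminal alkyne
Product: 24 6-chloro-8-hydroxy butanolide 2,9-bis(triethylsilyl) ether, via epoxy carbinol 22 (not isolated), via chlorohydrin ester 23 (not isolated)
Conditions: ClTi(O-iPr)3 (2.2 equiv), t-BuOOH (anhydrous, 2 equiv), 4 Å MS, CH2Cl2, −20 °C → rt
Reagents that add atoms: tert-butyl hydroperoxide, CC(C)(C)OO; chlorotitanium triisopropoxide, CC(C)O[Ti](Cl)(OC(C)C)OC(C)C
Why: Proposed new method: a Ti(IV)-templated oxidative chlorolactonization (anti-oxychlorination with reversed polarity, oxygen electrophilic and chloride nucleophilic) in which the C8 titanium alkoxide binds t-BuOOH and epoxidizes only its own allylic C6=C7 bond (rotamer with the bulky C9 branch anti to the peroxide and the propanoate arm beside H-7, giving the 6R,7S epoxide), the Ti–Cl unit then delivers chloride to C6 (C-3 of the epoxy alcohol and propargylic) with inversion, and the C7 titanium alkoxide transesterifies the γ-ester to close the butanolide with 6S,7R; the closest known reactions are Ti(O-iPr)4/t-BuOOH epoxidation of allylic alcohols, in situ chlorodiol formation with chlorotitanium–tartrate epoxidation catalysts, Ti-mediated C-3-selective opening of 2,3-epoxy alcohols and Ti-alkoxide transesterification, none shown as one cascade or on an enynyl tertiary carbinol.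

**Step 14**
Reactants: 24 6-chloro-8-hydroxy butanolide 2,9-bis(triethylsilyl) ether
Product: 25 butanolide 2,9-diol
Conditions: PPTS, MeOH–CH2Cl2, 0 °C → rt
Reagents that add atoms: none
Why: Acid-catalysed methanolysis removes the two triethylsilyl ethers while the aryl ether, lactone, propargylic chloride and tertiary alcohol are inert.

**Step 15**
Reactants: 25 butanolide 2,9-diol
Product: 26 butanolide 2,9-diacetate (seco-enyne)
Conditions: Ac2O, DMAP, pyridine, CH2Cl2, rt
Reagents that add atoms: acetic anhydride, CC(=O)OC(C)=O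
Why: DMAP-catalysed acylation esterifies the two secondary alcohols, and the hindered tertiary C8 hydroxyl does not react under these conditions.

**Step 16**
Reactants: 26 butanolide 2,9-diacetate (seco-enyne)
Product: 28 12-O-(4-methoxyphenyl) ether of the target, via triene 27 (not isolated)
Conditions: Grubbs II (15 mol %), C2H4 (1 atm), CH2Cl2, 40 °C; then Ar purge, toluene (1 mM), 80 °C
Reagents that add atoms: ethylene, C=C
Why: Tandem enyne cross-metathesis with ethylene turns the terminal alkyne into the 2-substituted buta-1,3-diene (C16 from ethylene), whose vinyl group then undergoes ring-closing metathesis with the C3 vinyl; the ten-membered ring accommodates only the Z C3=C4 alkene, and Ru tolerates the allylic chloride, lactone and free tertiary alcohol.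

**Step 17**
Reactants: 28 12-O-(4-methoxyphenyl) ether of the target
Product: 29 target (1S,2S,3Z,6S,7R,8R,9S,10S,11R,12R,17R)
Conditions: CAN, MeCN–H2O (4:1), 0 °C
Reagents that add atoms: none
Why: Oxidative dearylation: CAN oxidizes the electron-rich aryl ether to its radical cation, water attacks the ring and benzoquinone is expelled, so the C12–O bond is never broken (12R retained) and the acetates, chloride and lactone are untouched.

**Compound list**
1 | pent-1-en-3-one | C=CC(=O)CC | starting material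
2 | (Z)-3-(tert-butyldimethylsilyloxy)penta-1,3-diene | C/C=C(\O[Si](C)(C)C(C)(C)C)C=C | intermediate
3 | ethyl (E)-3-methyl-4-oxobut-2-enoate | CCOC(=O)/C=C(\C)C=O | starting material
4 | ethyl (1S,2R,6S)-3-(tert-butyldimethylsilyloxy)-6-formyl-2,6-dimethylcyclohex-3-ene-1-carboxylate (1β-Me, 1α-CHO, 10β-CO2Et, 11β-Me) | O=C[C@@]1(C)CC=C(O[Si](C)(C)C(C)(C)C)[C@H](C)[C@@H]1C(=O)OCC | intermediate
5 | hydroxy ester: (2S)-vinyl carbinol of 4 | C=C[C@H](O)[C@@]1(C)CC=C(O[Si](C)(C)C(C)(C)C)[C@H](C)[C@@H]1C(=O)OCC | intermediate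
6 | trans-fused O2–C9 γ-lactone (2S-vinyl) of the ring-A TBS enol ether | C=C[C@H](O3)[C@@]1(C)CC=C(O[Si](C)(C)C(C)(C)C)[C@H](C)[C@@H]1C3=O | intermediate
7 | O2–C9 lactone 12-oxo-13-ene (enone) | C=C[C@H](O3)[C@@]1(C)C=CC(=O)[C@H](C)[C@@H]1C3=O | intermediate
8 | O2–C9 lactone 12β-ol | C=C[C@H](O3)[C@@]1(C)C=C[C@H](O)[C@H](C)[C@@H]1C3=O | intermediate
9 | O2–C9 lactone 12α-(4-methoxyphenyl) ether | C=C[C@H](O3)[C@@]1(C)C=C[C@@H](Oc2ccc(OC)cc2)[C@H](C)[C@@H]1C3=O | intermediate
10 | ethyl vinyl ether | C=COCC | starting material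
11 | (2S)-2-hydroxy C9 ketone carrying a 1-ethoxyvinyl group (open form of the hemiketal) | C=C[C@H](O)[C@@]1(C)C=C[C@@H](Oc2ccc(OC)cc2)[C@H](C)[C@@H]1C(=O)C(=C)OCC | intermediate
12 | ethoxyvinyl diol (2S,9S) | C=C[C@H](O)[C@@]1(C)C=C[C@@H](Oc2ccc(OC)cc2)[C@H](C)[C@@H]1[C@H](O)C(=C)OCC | intermediate
13 | (2S,9S)-2,9-dihydroxy C8 methyl ketone | C=C[C@H](O)[C@@]1(C)C=C[C@@H](Oc2ccc(OC)cc2)[C@H](C)[C@@H]1[C@H](O)C(C)=O | intermediate
14 | 2,9-bis(triethylsilyl) ether methyl ketone | C=C[C@H](O[Si](CC)(CC)CC)[C@@]1(C)C=C[C@@H](Oc2ccc(OC)cc2)[C@H](C)[C@@H]1[C@H](O[Si](CC)(CC)CC)C(C)=O | intermediate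
15 | 3-(trimethylsilyl)prop-2-ynal | C[Si](C)(C)C#CC=O | starting material
16 | aldol: C6 β-hydroxy ketone (C6 epimers) | C=C[C@H](O[Si](CC)(CC)CC)[C@@]1(C)C=C[C@@H](Oc2ccc(OC)cc2)[C@H](C)[C@@H]1[C@H](O[Si](CC)(CC)CC)C(=O)CC(O)C#C[Si](C)(C)C | intermediate
17 | mesylate: C6 β-mesyloxy ketone | C=C[C@H](O[Si](CC)(CC)CC)[C@@]1(C)C=C[C@@H](Oc2ccc(OC)cc2)[C@H](C)[C@@H]1[C@H](O[Si](CC)(CC)CC)C(=O)CC(OS(C)(=O)=O)C#C[Si](C)(C)C | intermediate
18 | (6E)-enynone (C8 ketone, C6=C7, C4≡C5–SiMe3) | C=C[C@H](O[Si](CC)(CC)CC)[C@@]1(C)C=C[C@@H](Oc2ccc(OC)cc2)[C@H](C)[C@@H]1[C@H](O[Si](CC)(CC)CC)C(=O)/C=C/C#C[Si](C)(C)C | intermediate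
19 | methyl propanoate | CCC(=O)OC | starting material
20 | (8R,17R)-β-hydroxy methyl ester (TMS-enyne) | C=C[C@H](O[Si](CC)(CC)CC)[C@@]1(C)C=C[C@@H](Oc2ccc(OC)cc2)[C@H](C)[C@@H]1[C@H](O[Si](CC)(CC)CC)[C@@](O)(/C=C/C#C[Si](C)(C)C)[C@@H](C)C(=O)OC | intermediate
21 | (8R,17R)-β-hydroxy methyl ester with terminal alkyne | C=C[C@H](O[Si](CC)(CC)CC)[C@@]1(C)C=C[C@@H](Oc2ccc(OC)cc2)[C@H](C)[C@@H]1[C@H](O[Si](CC)(CC)CC)[C@@](O)(/C=C/C#C)[C@@H](C)C(=O)OC | intermediate
22 | epoxy carbinol: (6R,7S)-6,7-epoxide of 21 | C=C[C@H](O[Si](CC)(CC)CC)[C@@]1(C)C=C[C@@H](Oc2ccc(OC)cc2)[C@H](C)[C@@H]1[C@H](O[Si](CC)(CC)CC)[C@@](O)([C@H]3O[C@@H]3C#C)[C@@H](C)C(=O)OC | intermediate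
23 | chlorohydrin ester: (6S,7R)-6-chloro-7,8-diol methyl ester | C=C[C@H](O[Si](CC)(CC)CC)[C@@]1(C)C=C[C@@H](Oc2ccc(OC)cc2)[C@H](C)[C@@H]1[C@H](O[Si](CC)(CC)CC)[C@@](O)([C@@H](O)[C@H](C#C)Cl)[C@@H](C)C(=O)OC | intermediate
24 | 6-chloro-8-hydroxy butanolide (C19→O7) 2,9-bis(triethylsilyl) ether | C=C[C@H](O[Si](CC)(CC)CC)[C@@]1(C)C=C[C@@H](Oc2ccc(OC)cc2)[C@H](C)[C@@H]1[C@H](O[Si](CC)(CC)CC)[C@]3(O)[C@@H](C)C(=O)O[C@H]3[C@H](C#C)Cl | intermediate
25 | butanolide 2,9-diol | C=C[C@H](O)[C@@]1(C)C=C[C@@H](Oc2ccc(OC)cc2)[C@H](C)[C@@H]1[C@H](O)[C@]3(O)[C@@H](C)C(=O)O[C@H]3[C@H](C#C)Cl | intermediate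
26 | butanolide 2,9-diacetate (seco-enyne) | C=C[C@H](OC(C)=O)[C@@]1(C)C=C[C@@H](Oc2ccc(OC)cc2)[C@H](C)[C@@H]1[C@H](OC(C)=O)[C@]3(O)[C@@H](C)C(=O)O[C@H]3[C@H](C#C)Cl | intermediate
27 | triene: seco-compound with C5(=C16H2)–C4H=CH2 | C=C[C@H](OC(C)=O)[C@@]1(C)C=C[C@@H](Oc2ccc(OC)cc2)[C@H](C)[C@@H]1[C@H](OC(C)=O)[C@]3(O)[C@@H](C)C(=O)O[C@H]3[C@H](C(=C)C=C)Cl | intermediate
28 | 12-O-(4-methoxyphenyl) ether of the target | C=C1/C=C\[C@H](OC(C)=O)[C@@]2(C)C=C[C@@H](Oc3ccc(OC)cc3)[C@H](C)[C@@H]2[C@H](OC(C)=O)[C@]2(O)[C@@H](C)C(=O)O[C@H]2[C@H]1Cl | intermediate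
29 | CNP0253247.1, (1S,2S,3Z,6S,7R,8R,9S,10S,11R,12R,17R)-2,9-diacetoxy-6-chloro-8,12-dihydroxybriara-3,5(16),13-trien-19,7-olide | C=C1/C=C\[C@H](OC(C)=O)[C@@]2(C)C=C[C@@H](O)[C@H](C)[C@@H]2[C@H](OC(C)=O)[C@]2(O)[C@@H](C)C(=O)O[C@H]2[C@H]1Cl | target

**Totals**
Total step count: 17. Longest linear sequence: 17 steps (1 → 29).

**Steps most likely to fail, with fallbacks**

Step 2 (exo- and enantioselective cycloaddition). The fallback sets out from 2 and 3 and comes back at 6. The cycloaddition is run with an achiral Lewis acid (Me2AlCl, CH2Cl2, −78 °C), which keeps the exo preference of this diene class and gives racemic material: 4 together with the enantiomeric adduct F1. The racemate is put through the (−)-MIB-controlled vinylation and lactonization of step 3 unchanged. Because the ligand fixes C2 as S in both antipodes, 4 gives 6 while F1 gives, through the hydroxy ester F2, the diastereomeric lactone F3. Lactones 6 and F3 are separated by chromatography, so the asymmetric catalysis is replaced by a resolution as diastereomers.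

Step 13 (the proposed Ti-templated oxidative chlorolactonization). The fallback uses only known reactions, sets out from 21 and comes back at 24. Reagent-controlled Shi epoxidation of the E-enyne (D-fructose-derived ketone, Oxone, K2CO3 buffer, MeCN–dimethoxymethane–H2O, 0 °C) gives the epoxy carbinol 22, now isolated, with the trans-stilbene-oxide-type facial sense that corresponds to 6R,7S. Titanium-mediated C-3-selective opening with chloride (ClTi(O-iPr)3, CH2Cl2, 0 °C) gives the chlorohydrin ester 23 with inversion at the propargylic carbon. Acid-catalysed lactonization (CSA, CH2Cl2, rt) then gives 24. No new compound arises (F0).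

Step 16 (ten-membered ring by tandem enyne metathesis on the lactone). The fallback sets out from 21 and comes back at 28. It closes the carbocycle before the trans-fused butanolide exists and lets the lactone form inside the macrocycle. Shi epoxidation as above gives 22, which no longer contains the C6=C7 alkene that could divert metathesis into a seven-membered ring. Grubbs II under ethylene then converts 22 through the triene epoxy ester F4 into the macrocyclic vinyl epoxide F5. ClTi(O-iPr)3 opens F5 at the allylic C6 with inversion to the macrocyclic chlorohydrin ester F6, which lactonizes in the same flask to the macrocyclic chlorobutanolide bis(triethylsilyl) ether F7. PPTS in MeOH gives the macrocyclic 2,9-diol F8, and Ac2O/DMAP/pyridine gives 28.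

**Further compounds**
F1 | step 2 | enantiomeric adduct (ent-4) | O=C[C@]1(C)CC=C(O[Si](C)(C)C(C)(C)C)[C@@H](C)[C@H]1C(=O)OCC
F2 | step 2 | hydroxy ester (2S-vinyl carbinol of ent-4) | C=C[C@H](O)[C@]1(C)CC=C(O[Si](C)(C)C(C)(C)C)[C@@H](C)[C@H]1C(=O)OCC
F3 | step 2 | diastereomeric lactone (2S, ring A enantiomeric) | C=C[C@H](O3)[C@]1(C)CC=C(O[Si](C)(C)C(C)(C)C)[C@@H](C)[C@H]1C3=O
F0 | step 13 | none | none
F4 | step 16 | triene epoxy ester | C=C[C@H](O[Si](CC)(CC)CC)[C@@]1(C)C=C[C@@H](Oc2ccc(OC)cc2)[C@H](C)[C@@H]1[C@H](O[Si](CC)(CC)CC)[C@@](O)([C@H]3O[C@@H]3C(=C)C=C)[C@@H](C)C(=O)OC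
F5 | step 16 | macrocyclic vinyl epoxide | C=C1/C=C\[C@H](O[Si](CC)(CC)CC)[C@@]2(C)C=C[C@@H](Oc3ccc(OC)cc3)[C@H](C)[C@@H]2[C@H](O[Si](CC)(CC)CC)[C@](O)([C@@H](C)C(=O)OC)[C@H]4O[C@H]14
F6 | step 16 | macrocyclic chlorohydrin ester | C=C1/C=C\[C@H](O[Si](CC)(CC)CC)[C@@]2(C)C=C[C@@H](Oc3ccc(OC)cc3)[C@H](C)[C@@H]2[C@H](O[Si](CC)(CC)CC)[C@](O)([C@@H](C)C(=O)OC)[C@@H](O)[C@H]1Cl
F7 | step 16 | macrocyclic chlorobutanolide bis(triethylsilyl) ether | C=C1/C=C\[C@H](O[Si](CC)(CC)CC)[C@@]2(C)C=C[C@@H](Oc3ccc(OC)cc3)[C@H](C)[C@@H]2[C@H](O[Si](CC)(CC)CC)[C@]2(O)[C@@H](C)C(=O)O[C@H]2[C@H]1Cl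
F8 | step 16 | macrocyclic 2,9-diol | C=C1/C=C\[C@H](O)[C@@]2(C)C=C[C@@H](Oc3ccc(OC)cc3)[C@H](C)[C@@H]2[C@H](O)[C@]2(O)[C@@H](C)C(=O)O[C@H]2[C@H]1Cl
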